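## The problem

Compound **39** is a germacranolide-type sesquiterpenoid. A ten-membered carbocycle (C1–C10) is fused across C6/C7 to a butenolide (O–C12(=O)–C11=C7), and the tetrasubstituted C7=C11 bond carries the C13 acetoxymethyl group. The numbering used throughout is C1 (CH–OAc), C2, C3, C4 (epoxide C–CH3), C5 (epoxide CH), C6 (lactone CH–O), C7, C8 (CH–O-tigloyl), C9, C10 (CH–CH3), C11, C12 (lactone C=O) and C13 (CH2OAc).

- **Ring and stereocentres.** A medium ring has to be closed and six stereocentres set (1S, 4R, 5S, 6S, 8S, 10R).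
- **Which centre controls which.** C1 and C10 are neighbours in an anti relationship and can be set together in an open chain. C8 is insulated from them by C9 and from C6 by the sp2 carbon C7, so it needs reagent control. C4, C5 and C6 are contiguous, with a cis-fused epoxide that is erythro to the C6 oxygen.
- **The epoxide problem.** A C6 hydroxyl can deliver oxygen to a C4=C5 alkene, but only in the threo sense, so the carbinol has to be inverted afterwards.
- **Fragile groups.** The trisubstituted epoxide does not tolerate acid or strong Lewis acids. The butenolide has its γ-hydrogen (H6) next to the epoxide, so base can trigger eliminative epoxide opening. Three different esters forbid late hydrolysis, strong hydride or organometallic reagents.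
- **The tetrasubstituted alkene.** C11 carries two oxygenated methylenes that end up different (lactone carbonyl and CH2OAc), which normally raises an alkene-geometry problem.
- **Enabling feature.** The array C4(CH3)(O)–C5H(O)–C6H(O), with a cis epoxide, is the retron of a (Z)-trisubstituted secondary allylic alcohol. That alcohol is the adduct of a C5 alkenyl metal and a C6 aldehyde. A symmetric 2,2-dimethyl-1,3-dioxan-5-ylidene at C11 removes the geometry question and keeps the C6 hydroxyl free.

## Retrosynthesis

**C13 acetate and lactone (39 ⇒ 38 ⇒ 37 ⇒ 35).** The last bonds cut are the C13 acetate and the O6–C12 lactone bond. Acetate **39** comes from hydroxymethyl butenolide **38**, which comes from formyl butenolide **37**, which is the exhaustive oxidation product of triol **35**. Making the lactone last keeps the base-sensitive butenolide out of the route and leaves the C6 hydroxyl free for its earlier tasks. Closing the lactone earlier would remove the only group that can direct the epoxidation. Because C11 in **35** carries two identical CH2OH groups, only the one cis to C6 can lactonise. The forward reaction has to oxidise primary alcohols in the presence of an epoxide and two esters, then reduce an aldehyde beside a lactone.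

**Epoxide and C6 configuration (35 ⇒ 34 ⇒ 33 ⇒ 32 ⇒ 31).** Triol **35** is the deprotected form of erythro epoxy alcohol **34**. **34** is the chelation-controlled reduction product of epoxy ketone **33**, which comes from threo epoxy alcohol **32**, the hydroxyl-directed epoxidation product of (Z)-allylic alcohol **31**. A direct erythro-selective epoxidation of a (Z)-allylic alcohol has no reliable precedent. The threo delivery and the erythro reduction of epoxy ketones both do, so two extra steps buy two predictable stereochemical events. This removes three stereocentres and leaves one, C6, to be set in the ring closure.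

**Key cut, C5–C6 (31 ⇒ 29).** Opening the ring between C5 and C6 gives the (Z)-alkenyl iodide/enal **29**. The neighbouring C6–C7 cut would need a hindered, electron-poor tetrasubstituted alkenyl nucleophile. A C1–C10 cut would postpone two stereocentres to the ring stage. Olefin metathesis at C4=C5 would not control the geometry of a trisubstituted alkene in a ten-membered ring. The C5–C6 cut uses an unhindered trisubstituted alkenyl metal whose geometry is fixed beforehand, and an enal acceptor. The forward reaction must close a ten-membered ring, keep the Z geometry, and favour the 6S carbinol.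

**C7–C8 bond and the C8 stereocentre (29 ⇒ 28 ⇒ 27 ⇒ 26 ⇒ 25 ⇒ 24 ⇒ 15 + 21).** Enal **29** comes from primary alcohol **28** and PMB ether **27**. The C8 tiglate of **27** is installed on alcohol **26**, so the ester of the target doubles as the protecting group and no late deprotection is needed. **26** is the reagent-controlled reduction product of enone **25**, which is the oxidation product of the addition product **24** of aldehyde **15** and alkenyl bromide **21**. Direct addition cannot be expected to control C8 (the nearest stereocentre is 1,3-related through a methylene). The oxidation/oxazaborolidine reduction pair gives C8 a reliable handle. The organometallic step must spare the C5 iodide and the C1 acetate.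

**Dioxanylidene unit (21 ⇒ 20 ⇒ 17 ⇒ 16).** Bromide **21** is the PMB ether of bromo alcohol **20**, made from dibromoalkene **17**, the dibromo-olefination product of ketone **16**. The symmetry of **16** means the tetrasubstituted alkene has no geometry to control.

**C1–C10 bond (15 ⇒ 14 ⇒ 12 ⇒ 11 ⇒ 8 + 9).** Aldehyde **15** comes from alcohol **14**, the hydroboration product of acetate **12**. **12** is the acetate of homoallylic alcohol **11**, the anti-crotylation product of aldehyde **8** with boronate **9**. One step sets both C1 and C10, and the terminal alkene is the latent C8 aldehyde. An aldol route would place the carbonyl at C9 instead of C8.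

**C3–C4 bond (8 ⇒ 7 ⇒ 6 ⇒ 1 + 2).** Aldehyde **8** comes from alcohol **7** and silyl ether **6**. **6** is made by syn-carbocupration of propyne **2** with the copper reagent from bromide **1**, followed by iodination. This is the most direct way to a geometrically pure (Z)-1-iodo-2-methylalkene. Carboalumination would give the E isomer.

## Roads not taken

**Alternative 1: nickel-catalysed reductive ynal closure at C1–C10.**
- *Cut and key step.* The ring is opened between C1 and C10. Ni(cod)2, a bulky N-heterocyclic carbene and Et3SiH would couple the C1 aldehyde of ynal **A2** with the internal alkyne carbon, giving **A1** with a silylated C1 carbinol and an exocyclic C10 methylene.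
- *Merits.* The epoxide, C6 and the butenolide are built in the open chain, where reagent-controlled epoxidation of a (Z)-allylic alcohol sets C4/C5 without any inversion. In this respect it is better than the chosen plan.
- *Weak points.* C1 is formed in the closure far from any stereocentre, and C10 must then be set by hydrogenating the methylene of **A1** relative to C1, so the anti pair rests on two uncertain ring-level events. Zerovalent nickel also binds and couples electron-poor alkenes with alkynes, so the butenolide of **A2** competes with the aldehyde. The required regiochemistry at a terminal alkyne depends entirely on ligand size.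
- *Comparison.* The chosen plan sets C1/C10 in one well-understood open-chain step and brings only esters, a ketal and an enal into the ring closure. It pays with a two-step C6 inversion.

**Alternative 2: chromium-mediated closure at C6–C7 onto an epoxy aldehyde.**
- *Cut and key step.* The ring is opened between C6 and C7. CrCl2 with catalytic NiCl2 would convert the tetrasubstituted β-iodo enoate of **A4** into an alkenylchromium that adds to the epoxy aldehyde. The chromium alkoxide would then acylate on the cis methyl ester to give bicyclic lactone **A3** directly.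
- *Merits.* This is the shortest endgame of all. The epoxide comes from reagent-controlled epoxidation of a nerol-type alcohol, the lactone forms in the closure, and C12 and C13 are differentiated from the start. In step count after ring closure it is clearly better than the chosen plan.
- *Weak points.* **A4** needs a tetrasubstituted iodoalkene of defined geometry. Its alkenyl metal is hindered and deactivated by the ester, so addition in a ten-membered closure is slow. The α,β-epoxy aldehyde is exposed to Lewis-acidic trivalent chromium. C6 is set by the competition between Felkin control from the epoxide and ring constraints.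
- *Comparison.* The chosen plan offers a trivially accessible (Z)-iodide, a nucleophilic trisubstituted alkenylchromium, a robust enal acceptor, and no alkene-geometry problem at C7=C11. It pays with a longer sequence after the closure.

**Alternative 3: anionic oxy-Cope ring expansion.**
- *Cut and key step.* The C9–C10 bond is cut and the ring is traced back to cyclohexenol **A6**. KH/18-crown-6 would trigger a [3,3] shift that expands it to ten-membered ketone **A5**, with C10 set through a chair transition state.
- *Merits.* The ring forms without high dilution, C10 is set stereospecifically, and the (Z)-C4=C5 alkene is inherited from the six-membered ring. These are real advantages over any macrocyclisation.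
- *Weak points.* **A5** lacks C11–C13 and the C8 oxygen. The tetrasubstituted C7=C11 alkene, the C8 carbinol and the C1 carbinol would all have to be installed stereoselectively on a flexible ring. **A6** itself has three contiguous stereocentres and a (Z)-enol ether. Its C6 silyl ether sits next to the alkoxide and can migrate.
- *Comparison.* The chosen plan brings all thirteen skeletal carbons and every oxygen except the epoxide oxygen through the closure, at the cost of a dilution-dependent step.

Key step: step 17

Assumption 1: the (R)-configured BINOL phosphoric acid of step 4 is taken to direct the crotyl group to the Re face of aldehyde **8**, as it does with simple aldehydes; if the sense were opposite, the (S) acid would be used.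

Assumption 2: silyl ether **1** is purchased as such; it is otherwise one silylation away from 3-bromopropan-1-ol.

## Route

Step 1
Reactants: 1 (3-bromopropoxy)(tert-butyl)dimethylsilane; 2 propyne
Product: 6 (Z)-tert-butyl[(5-iodo-4-methylpent-4-en-1-yl)oxy]dimethylsilane, via Grignard reagent 3 (not isolated), via alkylcopper 4 (not isolated), via (Z)-alkenylcopper 5 (not isolated)
Conditions: Mg, Et2O, rt; CuBr·SMe2, Et2O/Me2S, −45 °C; propyne, −25 °C; I2, THF, −78 → 0 °C
Reagents that add atoms: iodine, II
Why: Normant carbocupration: the alkylcopper adds syn across propyne with the alkyl group on the internal carbon, and iodinolysis of the C–Cu bond with retention puts iodine cis to the chain, which fixes the later C4=C5 geometry.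

Step 2
Reactants: 6 (Z)-tert-butyl[(5-iodo-4-methylpent-4-en-1-yl)oxy]dimethylsilane
Product: 7 (Z)-5-iodo-4-methylpent-4-en-1-ol
Conditions: tetrabutylammonium fluoride, THF, 0 °C → rt
Reagents that add atoms: none
Why: Fluoride cleavage of a primary silyl ether; the alkenyl iodide is inert.

Step 3
Reactants: 7 (Z)-5-iodo-4-methylpent-4-en-1-ol
Product: 8 (Z)-5-iodo-4-methylpent-4-enal
Conditions: Dess–Martin periodinane, CH2Cl2, 0 °C → rt
Reagents that add atoms: none
Why: Dess–Martin oxidation of a primary alcohol stops at the aldehyde and does not touch the iodoalkene.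

Step 4
Reactants: 8 (Z)-5-iodo-4-methylpent-4-enal; 9 (E)-crotylboronic acid pinacol ester
Product: 11 (3R,4S,7Z)-8-iodo-3,7-dimethylocta-1,7-dien-4-ol, via pinacol borate ester 10 (not isolated)
Conditions: (R)-3,3′-bis(2,4,6-triisopropylphenyl)-1,1′-binaphthyl-2,2′-diyl hydrogen phosphate (5 mol%), toluene, −30 °C; aqueous work-up
Reagents that add atoms: none
Why: Chiral Brønsted acid-catalysed crotylboration through a closed chair transition state: the (E)-crotyl geometry gives the anti C1/C10 pair and the phosphate selects the Re face of the aldehyde, giving 4S (C1) and 3R (C10).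

Step 5
Reactants: 11 (3R,4S,7Z)-8-iodo-3,7-dimethylocta-1,7-dien-4-ol
Product: 12 (3R,4S,7Z)-8-iodo-3,7-dimethylocta-1,7-dien-4-yl acetate
Conditions: Ac2O, pyridine, 4-(dimethylamino)pyridine (cat.), CH2Cl2, 0 °C → rt
Reagents that add atoms: acetic anhydride, CC(=O)OC(C)=O
Why: Standard acylation installs the C1 acetate of the target at the outset, so it serves as its own protecting group.

Step 6
Reactants: 12 (3R,4S,7Z)-8-iodo-3,7-dimethylocta-1,7-dien-4-yl acetate
Product: 14 (3R,4S,7Z)-1-hydroxy-8-iodo-3,7-dimethyloct-7-en-4-yl acetate, via B-alkyl-9-borabicyclononane 13 (not isolated)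
Conditions: 9-BBN, THF, 0 °C → rt; 30% H2O2, aq NaOAc, 0 °C → rt
Reagents that add atoms: hydrogen peroxide, OO
Why: Anti-Markovnikov hydroboration–oxidation: 9-BBN selects the monosubstituted alkene over the deactivated trisubstituted iodoalkene, and the buffered oxidation spares the acetate.

Step 7
Reactants: 14 (3R,4S,7Z)-1-hydroxy-8-iodo-3,7-dimethyloct-7-en-4-yl acetate
Product: 15 (3R,4S,7Z)-8-iodo-3,7-dimethyl-1-oxooct-7-en-4-yl acetate
Conditions: Dess–Martin periodinane, CH2Cl2, rt
Reagents that add atoms: none
Why: Dess–Martin oxidation gives the C8 aldehyde under neutral conditions without epimerising C10, which is β to the carbonyl.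

Step 8
Reactants: 16 2,2-dimethyl-1,3-dioxan-5-one
Product: 17 5-(dibromomethylidene)-2,2-dimethyl-1,3-dioxane
Conditions: CBr4, PPh3, CH2Cl2, 0 °C → rt
Reagents that add atoms: carbon tetrabromide, BrC(Br)(Br)Br
Why: Ramirez dibromo-olefination (first stage of the Corey–Fuchs sequence); the α,α′-dialkoxy ketone is electrophilic enough to react with the dibromomethylene ylide.

Step 9
Reactants: 17 5-(dibromomethylidene)-2,2-dimethyl-1,3-dioxane
Product: 20 2-bromo-2-(2,2-dimethyl-1,3-dioxan-5-ylidene)ethan-1-ol, via lithium carbenoid 18 (not isolated), via bromo enal 19 (not isolated)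
Conditions: n-BuLi, THF/Et2O, −105 °C; DMF, −105 → −78 °C; MeOH then NaBH4, −78 → 0 °C
Reagents that add atoms: N,N-dimethylformamide, CN(C)C=O
Why: Bromine–lithium exchange gives a 1-bromo-1-lithioalkene that persists below −100 °C (a Fritsch–Buttenberg–Wiechell shift would have to form a seven-membered cycloalkyne); formylation and borohydride reduction in the same flask give the allylic alcohol. The alkene is symmetric, so no geometry arises.

Step 10
Reactants: 20 2-bromo-2-(2,2-dimethyl-1,3-dioxan-5-ylidene)ethan-1-ol
Product: 21 5-{1-bromo-2-[(4-methoxybenzyl)oxy]ethylidene}-2,2-dimethyl-1,3-dioxane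
Conditions: NaH, 4-methoxybenzyl chloride, Bu4NI (cat.), DMF, 0 °C → rt
Reagents that add atoms: 4-methoxybenzyl chloride, COc1ccc(CCl)cc1
Why: Williamson etherification under basic conditions keeps the acetonide intact; the PMB ether tolerates alkyllithium reagents and is later removed oxidatively.

Step 11
Reactants: 21 5-{1-bromo-2-[(4-methoxybenzyl)oxy]ethylidene}-2,2-dimethyl-1,3-dioxane; 15 (3R,4S,7Z)-8-iodo-3,7-dimethyl-1-oxooct-7-en-4-yl acetate
Product: 24 (5R,6S,9Z)-2-(2,2-dimethyl-1,3-dioxan-5-ylidene)-3-hydroxy-10-iodo-1-[(4-methoxybenzyl)oxy]-5,9-dimethyldec-9-en-6-yl acetate (both C3 epimers), via alkenyllithium 22 (not isolated), via alkenylcerium dichloride 23 (not isolated)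
Conditions: t-BuLi (2 equiv), THF, −78 °C; CeCl3, THF, −78 °C; then 15, −78 °C; aq NH4Cl
Reagents that add atoms: none
Why: Bromine–lithium exchange followed by transmetalation to trivalent cerium gives a weakly basic alkenyl nucleophile that adds to the aldehyde faster than it enolises it, attacks the acetate, or exchanges with the C5 iodide. C8 (C3 of this name) is formed unselectively and corrected in steps 12 and 13.

Step 12
Reactants: 24 (5R,6S,9Z)-2-(2,2-dimethyl-1,3-dioxan-5-ylidene)-3-hydroxy-10-iodo-1-[(4-methoxybenzyl)oxy]-5,9-dimethyldec-9-en-6-yl acetate (both C3 epimers)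
Product: 25 (5R,6S,9Z)-2-(2,2-dimethyl-1,3-dioxan-5-ylidene)-10-iodo-1-[(4-methoxybenzyl)oxy]-5,9-dimethyl-3-oxodec-9-en-6-yl acetate
Conditions: Dess–Martin periodinane, pyridine, CH2Cl2, 0 °C → rt
Reagents that add atoms: none
Why: Buffered Dess–Martin oxidation converges both epimers on one enone without harming the acetonide.

Step 13
Reactants: 25 (5R,6S,9Z)-2-(2,2-dimethyl-1,3-dioxan-5-ylidene)-10-iodo-1-[(4-methoxybenzyl)oxy]-5,9-dimethyl-3-oxodec-9-en-6-yl acetate
Product: 26 (3S,5R,6S,9Z)-2-(2,2-dimethyl-1,3-dioxan-5-ylidene)-3-hydroxy-10-iodo-1-[(4-methoxybenzyl)oxy]-5,9-dimethyldec-9-en-6-yl acetate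
Conditions: (R)-1-methyl-3,3-diphenylhexahydropyrrolo[1,2-c][1,3,2]oxazaborole (1 equiv), catecholborane, toluene, −78 °C
Reagents that add atoms: none
Why: Corey–Bakshi–Shibata reduction: the α-branched tetrasubstituted alkenyl group is the large substituent and the C9 methylene the small one, so the (R)-oxazaborolidine delivers hydride to give the 8S carbinol (3S here). Catecholborane does not reduce esters or hydroborate the alkenes at this temperature.

Step 14
Reactants: 26 (3S,5R,6S,9Z)-2-(2,2-dimethyl-1,3-dioxan-5-ylidene)-3-hydroxy-10-iodo-1-[(4-methoxybenzyl)oxy]-5,9-dimethyldec-9-en-6-yl acetate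
Product: 27 (3S,5R,6S,9Z)-6-acetoxy-2-(2,2-dimethyl-1,3-dioxan-5-ylidene)-10-iodo-1-[(4-methoxybenzyl)oxy]-5,9-dimethyldec-9-en-3-yl (E)-2-methylbut-2-enoate
Conditions: tiglic acid, 2,4,6-trichlorobenzoyl chloride, Et3N, toluene, rt; then 26, 4-(dimethylamino)pyridine, toluene, rt → 40 °C
Reagents that add atoms: tiglic acid, C/C=C(\C)C(=O)O
Why: Yamaguchi esterification acylates the hindered allylic alcohol through the mixed anhydride without the ketene-type deconjugation seen with enoyl chlorides. The tiglate of the target then protects C8 for the rest of the route.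

Step 15
Reactants: 27 (3S,5R,6S,9Z)-6-acetoxy-2-(2,2-dimethyl-1,3-dioxan-5-ylidene)-10-iodo-1-[(4-methoxybenzyl)oxy]-5,9-dimethyldec-9-en-3-yl (E)-2-methylbut-2-enoate
Product: 28 (3S,5R,6S,9Z)-6-acetoxy-1-hydroxy-2-(2,2-dimethyl-1,3-dioxan-5-ylidene)-10-iodo-5,9-dimethyldec-9-en-3-yl (E)-2-methylbut-2-enoate
Conditions: DDQ, CH2Cl2/pH 7 buffer, 0 °C
Reagents that add atoms: none
Why: Oxidative PMB cleavage under buffered conditions leaves the acetonide, both esters and the alkenyl iodide alone; the product is oxidised at once to avoid tiglate migration to the new primary hydroxyl.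

Step 16
Reactants: 28 (3S,5R,6S,9Z)-6-acetoxy-1-hydroxy-2-(2,2-dimethyl-1,3-dioxan-5-ylidene)-10-iodo-5,9-dimethyldec-9-en-3-yl (E)-2-methylbut-2-enoate
Product: 29 (3S,5R,6S,9Z)-6-acetoxy-2-(2,2-dimethyl-1,3-dioxan-5-ylidene)-10-iodo-5,9-dimethyl-1-oxodec-9-en-3-yl (E)-2-methylbut-2-enoate
Conditions: MnO2, CH2Cl2, rt
Reagents that add atoms: none
Why: Neutral allylic oxidation with MnO2 gives the C6 enal. There is no α-hydrogen on C7, so the β-acyloxy group at C8 cannot eliminate.

Step 17
Reactants: 29 (3S,5R,6S,9Z)-6-acetoxy-2-(2,2-dimethyl-1,3-dioxan-5-ylidene)-10-iodo-5,9-dimethyl-1-oxodec-9-en-3-yl (E)-2-methylbut-2-enoate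
Product: 31 (1S,4Z,6S,8S,10R)-7-(2,2-dimethyl-1,3-dioxan-5-ylidene)-6-hydroxy-4,10-dimethyl-8-tigloyloxycyclodec-4-en-1-yl acetate, via alkenylchromium dichloride 30 (not isolated)
Conditions: CrCl2 (10 equiv), NiCl2 (0.1 equiv), degassed DMSO, rt, slow addition to 0.002 M
Reagents that add atoms: none
Why: Zerovalent nickel, formed from NiCl2 and CrCl2, inserts into the C5–I bond with retention and hands the alkenyl group to trivalent chromium; alkenylchromium 30 then adds 1,2 to the C6 formyl group. The closest known reaction type is the intramolecular Nozaki–Hiyama–Kishi coupling of alkenyl iodides with aldehydes, which closes medium and large carbocycles. The ten-membered ring closes by a 10-exo-trig attack of C5 on C6 under high dilution. The new C6 stereocentre is controlled by C8: allylic 1,3-strain against the dioxane methylenes holds H8 in the C7=C11 plane, so the C8–C9 bond and the tigloyloxy group lie on opposite faces. To avoid a syn-pentane contact between C5 and C9, the alkenyl carbon should reach the s-trans formyl group from the face opposite C9, that is syn to the C8 oxygen, which gives 6S. The step needs retention of the Z geometry, secured by the stereoretentive oxidative addition and transmetalation. It needs chemoselectivity for the aldehyde, secured by the low reactivity of organochromium reagents towards esters, ketals and enoates. It needs cyclisation over oligomerisation, helped by dilution and by the Z alkene and the sp2 C7 that shorten the effective chain. The facial preference at C6 is the least secure of these.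

Step 18
Reactants: 31 (1S,4Z,6S,8S,10R)-7-(2,2-dimethyl-1,3-dioxan-5-ylidene)-6-hydroxy-4,10-dimethyl-8-tigloyloxycyclodec-4-en-1-yl acetate
Product: 32 (1S,4R,5S,6R,8S,10R)-7-(2,2-dimethyl-1,3-dioxan-5-ylidene)-4,5-epoxy-6-hydroxy-4,10-dimethyl-8-tigloyloxycyclodecyl acetate (threo epoxy alcohol)
Conditions: VO(acac)2 (10 mol%), t-BuOOH (decane), CH2Cl2, 0 °C → rt
Reagents that add atoms: tert-butyl hydroperoxide, CC(C)(C)OO
Why: Hydroxyl-directed vanadium-catalysed epoxidation: with H6 eclipsing the C4=C5 bond (allylic 1,3-strain against C3), the metal-bound peroxide delivers oxygen to the face syn to the C6 oxygen, giving the threo epoxy alcohol with 4R,5S. The C7=C11 alkene is flanked by four allylic C–O bonds and is far less nucleophilic.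

Step 19
Reactants: 32 (1S,4R,5S,6R,8S,10R)-7-(2,2-dimethyl-1,3-dioxan-5-ylidene)-4,5-epoxy-6-hydroxy-4,10-dimethyl-8-tigloyloxycyclodecyl acetate (threo epoxy alcohol)
Product: 33 (1S,4R,5R,8S,10R)-7-(2,2-dimethyl-1,3-dioxan-5-ylidene)-4,5-epoxy-4,10-dimethyl-6-oxo-8-tigloyloxycyclodecyl acetate
Conditions: Dess–Martin periodinane, pyridine, CH2Cl2, 0 °C → rt
Reagents that add atoms: none
Why: Buffered Dess–Martin oxidation gives the α,β-epoxy ketone without opening the epoxide. The C5 descriptor changes to R only because the CIP priorities change.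

Step 20
Reactants: 33 (1S,4R,5R,8S,10R)-7-(2,2-dimethyl-1,3-dioxan-5-ylidene)-4,5-epoxy-4,10-dimethyl-6-oxo-8-tigloyloxycyclodecyl acetate
Product: 34 (1S,4R,5S,6S,8S,10R)-7-(2,2-dimethyl-1,3-dioxan-5-ylidene)-4,5-epoxy-6-hydroxy-4,10-dimethyl-8-tigloyloxycyclodecyl acetate (erythro epoxy alcohol)
Conditions: Zn(BH4)2, Et2O, −20 → 0 °C
Reagents that add atoms: none
Why: Chelation-controlled reduction of an α,β-epoxy ketone: zinc bridges the carbonyl and epoxide oxygens and hydride attacks the exposed face of the chelate, giving the erythro alcohol, which is the 6S configuration of the target. The reagent reduces the twisted enone 1,2 and leaves the esters alone.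

Step 21
Reactants: 34 (1S,4R,5S,6S,8S,10R)-7-(2,2-dimethyl-1,3-dioxan-5-ylidene)-4,5-epoxy-6-hydroxy-4,10-dimethyl-8-tigloyloxycyclodecyl acetate (erythro epoxy alcohol)
Product: 35 (1S,4R,5S,6S,8S,10R)-7-(1,3-dihydroxypropan-2-ylidene)-4,5-epoxy-6-hydroxy-4,10-dimethyl-8-tigloyloxycyclodecyl acetate
Conditions: pyridinium p-toluenesulfonate (0.2 equiv), MeOH, 0 °C → rt
Reagents that add atoms: none
Why: Mild transketalisation removes the acetonide, which is strained by allylic 1,3-strain on both sides of the exocyclic alkene and so is unusually labile. The epoxide, deactivated at C5 by the adjacent carbinol, should survive the weak acid.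

Step 22
Reactants: 35 (1S,4R,5S,6S,8S,10R)-7-(1,3-dihydroxypropan-2-ylidene)-4,5-epoxy-6-hydroxy-4,10-dimethyl-8-tigloyloxycyclodecyl acetate
Product: 37 (1S,4R,5S,6S,8S,10R)-1-acetoxy-4,5-epoxy-13-oxo-8-tigloyloxygermacr-7(11)-en-12,6-olide, via lactol aldehyde 36 (not isolated)
Conditions: 2,2,6,6-tetramethylpiperidin-1-oxyl (0.3 equiv), PhI(OAc)2 (3.5 equiv), CH2Cl2, rt
Reagents that add atoms: none
Why: Nitroxyl-catalysed oxidative lactonisation: both primary allylic alcohols are oxidised, and only the aldehyde cis to C6 is trapped by the C6 hydroxyl as a lactol and oxidised on to the butenolide. The other remains as the C13 aldehyde, so C12 and C13 are differentiated by geometry alone.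

Step 23
Reactants: 37 (1S,4R,5S,6S,8S,10R)-1-acetoxy-4,5-epoxy-13-oxo-8-tigloyloxygermacr-7(11)-en-12,6-olide
Product: 38 (1S,4R,5S,6S,8S,10R)-1-acetoxy-4,5-epoxy-13-hydroxy-8-tigloyloxygermacr-7(11)-en-12,6-olide
Conditions: NaBH4, CeCl3·7H2O, MeOH, −78 °C
Reagents that add atoms: none
Why: Luche reduction: cerium-modified borohydride reduces the aldehyde 1,2 at low temperature, faster than it attacks the lactone, the esters or the fully substituted β-carbon, and the low basicity protects the γ-hydrogen next to the epoxide.

Step 24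
Reactants: 38 (1S,4R,5S,6S,8S,10R)-1-acetoxy-4,5-epoxy-13-hydroxy-8-tigloyloxygermacr-7(11)-en-12,6-olide
Product: 39 (1S,4R,5S,6S,8S,10R)-1,13-diacetoxy-4,5-epoxy-8-tigloyloxygermacr-7(11)-en-12,6-olide (CNP0287840.1)
Conditions: Ac2O, pyridine, 4-(dimethylamino)pyridine (cat.), CH2Cl2, 0 °C
Reagents that add atoms: acetic anhydride, CC(=O)OC(C)=O
Why: Acetylation of the primary allylic alcohol under weakly basic conditions completes the target without disturbing the butenolide or the epoxide.

## Compound list

1 | (3-bromopropoxy)(tert-butyl)dimethylsilane | CC(C)(C)[Si](C)(C)OCCCBr | starting material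
2 | propyne | CC#C | starting material
3 | 3-(tert-butyldimethylsilyloxy)propylmagnesium bromide (formed in the flask) | CC(C)(C)[Si](C)(C)OCCC[Mg]Br | intermediate
4 | 3-(tert-butyldimethylsilyloxy)propylcopper (formed in the flask) | CC(C)(C)[Si](C)(C)OCCC[Cu] | intermediate
5 | (Z)-5-(tert-butyldimethylsilyloxy)-2-methylpent-1-enylcopper (formed in the flask) | CC(C)(C)[Si](C)(C)OCCC/C(C)=C\[Cu] | intermediate
6 | (Z)-tert-butyl[(5-iodo-4-methylpent-4-en-1-yl)oxy]dimethylsilane | CC(C)(C)[Si](C)(C)OCCC/C(C)=C\I | intermediate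
7 | (Z)-5-iodo-4-methylpent-4-en-1-ol | OCCC/C(C)=C\I | intermediate
8 | (Z)-5-iodo-4-methylpent-4-enal | O=CCC/C(C)=C\I | intermediate
9 | (E)-crotylboronic acid pinacol ester | C/C=C/CB1OC(C)(C)C(C)(C)O1 | starting material
10 | pinacol borate ester of alcohol 11 (formed in the flask) | I/C=C(/C)CC[C@H](OB1OC(C)(C)C(C)(C)O1)[C@H](C)C=C | intermediate
11 | (3R,4S,7Z)-8-iodo-3,7-dimethylocta-1,7-dien-4-ol | I/C=C(/C)CC[C@H](O)[C@H](C)C=C | intermediate
12 | (3R,4S,7Z)-8-iodo-3,7-dimethylocta-1,7-dien-4-yl acetate | I/C=C(/C)CC[C@H](OC(C)=O)[C@H](C)C=C | intermediate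
13 | B-alkyl-9-borabicyclo[3.3.1]nonane from 12 (formed in the flask) | I/C=C(/C)CC[C@H](OC(C)=O)[C@H](C)CCB1C2CCCC1CCC2 | intermediate
14 | (3R,4S,7Z)-1-hydroxy-8-iodo-3,7-dimethyloct-7-en-4-yl acetate | I/C=C(/C)CC[C@H](OC(C)=O)[C@H](C)CCO | intermediate
15 | (3R,4S,7Z)-8-iodo-3,7-dimethyl-1-oxooct-7-en-4-yl acetate | I/C=C(/C)CC[C@H](OC(C)=O)[C@H](C)CC=O | intermediate
16 | 2,2-dimethyl-1,3-dioxan-5-one | CC1(C)OCC(=O)CO1 | starting material
17 | 5-(dibromomethylidene)-2,2-dimethyl-1,3-dioxane | CC1(C)OCC(=C(Br)Br)CO1 | intermediate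
18 | 5-[bromo(lithio)methylidene]-2,2-dimethyl-1,3-dioxane (formed in the flask) | CC1(C)OCC(=C([Li])Br)CO1 | intermediate
19 | 2-bromo-2-(2,2-dimethyl-1,3-dioxan-5-ylidene)acetaldehyde (formed in the flask) | CC1(C)OCC(=C(Br)C=O)CO1 | intermediate
20 | 2-bromo-2-(2,2-dimethyl-1,3-dioxan-5-ylidene)ethan-1-ol | CC1(C)OCC(=C(Br)CO)CO1 | intermediate
21 | 5-{1-bromo-2-[(4-methoxybenzyl)oxy]ethylidene}-2,2-dimethyl-1,3-dioxane | COc1ccc(COCC(Br)=C2COC(C)(C)OC2)cc1 | intermediate
22 | alkenyllithium from 21 (formed in the flask) | COc1ccc(COCC([Li])=C2COC(C)(C)OC2)cc1 | intermediate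
23 | alkenylcerium dichloride from 22 (formed in the flask) | COc1ccc(COCC([Ce](Cl)Cl)=C2COC(C)(C)OC2)cc1 | intermediate
24 | (5R,6S,9Z)-2-(2,2-dimethyl-1,3-dioxan-5-ylidene)-3-hydroxy-10-iodo-1-[(4-methoxybenzyl)oxy]-5,9-dimethyldec-9-en-6-yl acetate, both C3 (= C8) epimers | I/C=C(/C)CC[C@H](OC(C)=O)[C@H](C)CC(O)C(COCc1ccc(OC)cc1)=C1COC(C)(C)OC1 | intermediate
25 | (5R,6S,9Z)-2-(2,2-dimethyl-1,3-dioxan-5-ylidene)-10-iodo-1-[(4-methoxybenzyl)oxy]-5,9-dimethyl-3-oxodec-9-en-6-yl acetate | I/C=C(/C)CC[C@H](OC(C)=O)[C@H](C)CC(=O)C(COCc1ccc(OC)cc1)=C1COC(C)(C)OC1 | intermediate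
26 | (3S,5R,6S,9Z)-2-(2,2-dimethyl-1,3-dioxan-5-ylidene)-3-hydroxy-10-iodo-1-[(4-methoxybenzyl)oxy]-5,9-dimethyldec-9-en-6-yl acetate | I/C=C(/C)CC[C@H](OC(C)=O)[C@H](C)C[C@H](O)C(COCc1ccc(OC)cc1)=C1COC(C)(C)OC1 | intermediate
27 | (3S,5R,6S,9Z)-6-acetoxy-2-(2,2-dimethyl-1,3-dioxan-5-ylidene)-10-iodo-1-[(4-methoxybenzyl)oxy]-5,9-dimethyldec-9-en-3-yl (E)-2-methylbut-2-enoate | I/C=C(/C)CC[C@H](OC(C)=O)[C@H](C)C[C@H](OC(=O)/C(C)=C/C)C(COCc1ccc(OC)cc1)=C1COC(C)(C)OC1 | intermediate
28 | (3S,5R,6S,9Z)-6-acetoxy-1-hydroxy-2-(2,2-dimethyl-1,3-dioxan-5-ylidene)-10-iodo-5,9-dimethyldec-9-en-3-yl (E)-2-methylbut-2-enoate | I/C=C(/C)CC[C@H](OC(C)=O)[C@H](C)C[C@H](OC(=O)/C(C)=C/C)C(CO)=C1COC(C)(C)OC1 | intermediate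
29 | (3S,5R,6S,9Z)-6-acetoxy-2-(2,2-dimethyl-1,3-dioxan-5-ylidene)-10-iodo-5,9-dimethyl-1-oxodec-9-en-3-yl (E)-2-methylbut-2-enoate (precursor of the key step) | I/C=C(/C)CC[C@H](OC(C)=O)[C@H](C)C[C@H](OC(=O)/C(C)=C/C)C(C=O)=C1COC(C)(C)OC1 | intermediate
30 | (Z)-alkenylchromium dichloride from 29 (formed in the flask) | Cl[Cr](Cl)/C=C(/C)CC[C@H](OC(C)=O)[C@H](C)C[C@H](OC(=O)/C(C)=C/C)C(C=O)=C1COC(C)(C)OC1 | intermediate
31 | (1S,4Z,6S,8S,10R)-7-(2,2-dimethyl-1,3-dioxan-5-ylidene)-6-hydroxy-4,10-dimethyl-8-tigloyloxycyclodec-4-en-1-yl acetate (product of the key step) | C/C=C(\C)C(=O)O[C@H]1C[C@@H](C)[C@@H](OC(C)=O)CC/C(C)=C\[C@H](O)C1=C1COC(C)(C)OC1 | intermediate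
32 | (1S,4R,5S,6R,8S,10R)-7-(2,2-dimethyl-1,3-dioxan-5-ylidene)-4,5-epoxy-6-hydroxy-4,10-dimethyl-8-tigloyloxycyclodecyl acetate (threo) | C/C=C(\C)C(=O)O[C@H]1C[C@@H](C)[C@@H](OC(C)=O)CC[C@@]2(C)O[C@H]2[C@H](O)C1=C1COC(C)(C)OC1 | intermediate
33 | (1S,4R,5R,8S,10R)-7-(2,2-dimethyl-1,3-dioxan-5-ylidene)-4,5-epoxy-4,10-dimethyl-6-oxo-8-tigloyloxycyclodecyl acetate | C/C=C(\C)C(=O)O[C@H]1C[C@@H](C)[C@@H](OC(C)=O)CC[C@@]2(C)O[C@H]2C(=O)C1=C1COC(C)(C)OC1 | intermediate
34 | (1S,4R,5S,6S,8S,10R)-7-(2,2-dimethyl-1,3-dioxan-5-ylidene)-4,5-epoxy-6-hydroxy-4,10-dimethyl-8-tigloyloxycyclodecyl acetate (erythro) | C/C=C(\C)C(=O)O[C@H]1C[C@@H](C)[C@@H](OC(C)=O)CC[C@@]2(C)O[C@H]2[C@@H](O)C1=C1COC(C)(C)OC1 | intermediate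
35 | (1S,4R,5S,6S,8S,10R)-7-(1,3-dihydroxypropan-2-ylidene)-4,5-epoxy-6-hydroxy-4,10-dimethyl-8-tigloyloxycyclodecyl acetate | C/C=C(\C)C(=O)O[C@H]1C[C@@H](C)[C@@H](OC(C)=O)CC[C@@]2(C)O[C@H]2[C@@H](O)C1=C(CO)CO | intermediate
36 | C12 lactol carrying the C13 formyl group, both C12 epimers (formed in the flask) | C/C=C(\C)C(=O)O[C@H]1C[C@@H](C)[C@@H](OC(C)=O)CC[C@@]2(C)O[C@H]2[C@H]2OC(O)C(C=O)=C12 | intermediate
37 | (1S,4R,5S,6S,8S,10R)-1-acetoxy-4,5-epoxy-13-oxo-8-tigloyloxygermacr-7(11)-en-12,6-olide | C/C=C(\C)C(=O)O[C@H]1C[C@@H](C)[C@@H](OC(C)=O)CC[C@@]2(C)O[C@H]2[C@H]2OC(=O)C(C=O)=C12 | intermediate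
38 | (1S,4R,5S,6S,8S,10R)-1-acetoxy-4,5-epoxy-13-hydroxy-8-tigloyloxygermacr-7(11)-en-12,6-olide | C/C=C(\C)C(=O)O[C@H]1C[C@@H](C)[C@@H](OC(C)=O)CC[C@@]2(C)O[C@H]2[C@H]2OC(=O)C(CO)=C12 | intermediate
39 | (1S,4R,5S,6S,8S,10R)-1,13-diacetoxy-4,5-epoxy-8-tigloyloxygermacr-7(11)-en-12,6-olide (CNP0287840.1) | C/C=C(\C)C(=O)O[C@H]1C[C@@H](C)[C@@H](OC(C)=O)CC[C@@]2(C)O[C@H]2[C@H]2OC(=O)C(COC(C)=O)=C12 | target

## Step count and weak points

Total: 24 steps. Longest linear sequence: 21 steps (steps 1–7, then 11–24). The dioxanylidene fragment takes 3 steps (8–10).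

**Step 17 (key step).** The most likely failure is poor facial selectivity at C6. The preference for 6S rests on a conformational argument about the forming ring, not on a nearby directing group, and a medium-ring transition state may override it. Oligomerisation is the second concern. Fallback: the closure is run from **29** without regard to selectivity. The material, containing the 6-epimeric alcohol F1, is oxidised with Dess–Martin periodinane/pyridine to the cross-conjugated dienone F2. F2 is reduced with the (R)-oxazaborolidine of step 13 and catecholborane, with the tetrasubstituted alkenyl group acting as the large substituent, which returns the route to **31**. C6 is then set by the reagent instead of the ring closure.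

**Step 18.** The risk is insufficient facial selectivity or slow oxygen transfer, because the medium-ring conformation may hold the C6 oxygen away from the alkene face it must reach. Attack on C7=C11 is a smaller risk. Fallback: a Shi epoxidation of **31**, using the fructose-derived ketone catalyst of the antipode assigned by the spiro transition-state model, with Oxone in buffered MeCN/dimethoxymethane–water at 0 °C. This sets the epoxide by reagent control and returns to **32**.

**Step 20.** The risk is erosion of the erythro preference, because the ring may not allow the planar zinc chelate of carbonyl and epoxide oxygens. Fallback: the ketone is bypassed. Threo alcohol **32** is inverted by a Mitsunobu reaction with chloroacetic acid, diisopropyl azodicarboxylate and PPh3, giving the inverted chloroacetate F3. SN2′ attack would have to occur at the quaternary C11 and is not expected. The chloroacetyl group is removed with thiourea and NaHCO3 in EtOH, which spares the acetate and the tiglate, returning to **34**.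

**Step 21.** The risk is acid-induced opening of the trisubstituted epoxide, by methanol or by a liberated primary hydroxyl, during acetonide cleavage. Fallback: the acetonide is exchanged before any epoxide exists. From **31**, pyridinium p-toluenesulfonate in MeOH gives the alkene triol F4. TBSCl/imidazole at 0 °C silylates the two primary hydroxyls to give the bis-silyl ether F5, leaving the hindered C6 hydroxyl free. The conditions of steps 18–20 are then repeated to give the threo epoxy alcohol F6, the epoxy ketone F7 and the erythro epoxy alcohol F8. Acetic acid-buffered tetrabutylammonium fluoride releases **35** without any acid.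

**Steps 22 and 23.** The risk lies in the handling of **37**. Its C6 hydrogen is activated by both the lactone and the formyl group, so base can trigger eliminative opening of the adjacent epoxide, and hydride may add in conjugate fashion. Fallback: the aldehyde is never formed. Triol **35** is subjected to an Oppenauer-type transfer dehydrogenation with Cp*RuCl(Ph2PCH2CH2NH2), catalytic KOt-Bu and two equivalents of acetone in toluene. Under reversible hydrogen transfer with a limited amount of acceptor, the only strongly downhill outlet is the passage through the C12 lactol F9 to the lactone. The C13 alcohol is left untouched, and the route rejoins at **38**.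

## Further compounds

F1 | step 17 | (1S,4Z,6R,8S,10R)-7-(2,2-dimethyl-1,3-dioxan-5-ylidene)-6-hydroxy-4,10-dimethyl-8-tigloyloxycyclodec-4-en-1-yl acetate (6-epimer of 31) | C/C=C(\C)C(=O)O[C@H]1C[C@@H](C)[C@@H](OC(C)=O)CC/C(C)=C\[C@@H](O)C1=C1COC(C)(C)OC1
F2 | step 17 | (1S,4Z,8S,10R)-7-(2,2-dimethyl-1,3-dioxan-5-ylidene)-4,10-dimethyl-6-oxo-8-tigloyloxycyclodec-4-en-1-yl acetate | C/C=C(\C)C(=O)O[C@H]1C[C@@H](C)[C@@H](OC(C)=O)CC/C(C)=C\C(=O)C1=C1COC(C)(C)OC1
F0 | step 18 | none | none
F3 | step 20 | (1S,4R,5S,6S,8S,10R)-6-chloroacetoxy-7-(2,2-dimethyl-1,3-dioxan-5-ylidene)-4,5-epoxy-4,10-dimethyl-8-tigloyloxycyclodecyl acetate | C/C=C(\C)C(=O)O[C@H]1C[C@@H](C)[C@@H](OC(C)=O)CC[C@@]2(C)O[C@H]2[C@@H](OC(=O)CCl)C1=C1COC(C)(C)OC1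
F4 | step 21 | (1S,4Z,6S,8S,10R)-7-(1,3-dihydroxypropan-2-ylidene)-6-hydroxy-4,10-dimethyl-8-tigloyloxycyclodec-4-en-1-yl acetate | C/C=C(\C)C(=O)O[C@H]1C[C@@H](C)[C@@H](OC(C)=O)CC/C(C)=C\[C@H](O)C1=C(CO)CO
F5 | step 21 | (1S,4Z,6S,8S,10R)-7-[1,3-bis(tert-butyldimethylsilyloxy)propan-2-ylidene]-6-hydroxy-4,10-dimethyl-8-tigloyloxycyclodec-4-en-1-yl acetate | C/C=C(\C)C(=O)O[C@H]1C[C@@H](C)[C@@H](OC(C)=O)CC/C(C)=C\[C@H](O)C1=C(CO[Si](C)(C)C(C)(C)C)CO[Si](C)(C)C(C)(C)C
F6 | step 21 | (1S,4R,5S,6R,8S,10R)-7-[1,3-bis(tert-butyldimethylsilyloxy)propan-2-ylidene]-4,5-epoxy-6-hydroxy-4,10-dimethyl-8-tigloyloxycyclodecyl acetate (threo) | C/C=C(\C)C(=O)O[C@H]1C[C@@H](C)[C@@H](OC(C)=O)CC[C@@]2(C)O[C@H]2[C@H](O)C1=C(CO[Si](C)(C)C(C)(C)C)CO[Si](C)(C)C(C)(C)C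
F7 | step 21 | (1S,4R,5R,8S,10R)-7-[1,3-bis(tert-butyldimethylsilyloxy)propan-2-ylidene]-4,5-epoxy-4,10-dimethyl-6-oxo-8-tigloyloxycyclodecyl acetate | C/C=C(\C)C(=O)O[C@H]1C[C@@H](C)[C@@H](OC(C)=O)CC[C@@]2(C)O[C@H]2C(=O)C1=C(CO[Si](C)(C)C(C)(C)C)CO[Si](C)(C)C(C)(C)C
F8 | step 21 | (1S,4R,5S,6S,8S,10R)-7-[1,3-bis(tert-butyldimethylsilyloxy)propan-2-ylidene]-4,5-epoxy-6-hydroxy-4,10-dimethyl-8-tigloyloxycyclodecyl acetate (erythro) | C/C=C(\C)C(=O)O[C@H]1C[C@@H](C)[C@@H](OC(C)=O)CC[C@@]2(C)O[C@H]2[C@@H](O)C1=C(CO[Si](C)(C)C(C)(C)C)CO[Si](C)(C)C(C)(C)C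
F9 | step 23 | C12 lactol carrying the free C13 hydroxymethyl group, both C12 epimers | C/C=C(\C)C(=O)O[C@H]1C[C@@H](C)[C@@H](OC(C)=O)CC[C@@]2(C)O[C@H]2[C@H]2OC(O)C(CO)=C12
A1 | alternative 1 | 10-methylene ten-membered epoxy butenolide with C1 triethylsilyl ether, C8 PMB ether and C13 silyl ether | COc1ccc(CO[C@H]2CC(=C)[C@@H](O[Si](CC)(CC)CC)CC[C@@]3(C)O[C@H]3[C@H]3OC(=O)C(CO[Si](C)(C)C(C)(C)C)=C23)cc1
A2 | alternative 1 | open-chain ynal: butenolide carrying the C8 PMB-oxy but-3-ynyl arm and the epoxide chain ending in the C1 aldehyde | C#CC[C@H](OCc1ccc(OC)cc1)C1=C(CO[Si](C)(C)C(C)(C)C)C(=O)O[C@@H]1[C@@H]1O[C@]1(C)CCC=O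
A3 | alternative 2 | bicyclic epoxy butenolide with C1 acetate and C8, C13 silyl ethers | CC(C)(C)[Si](C)(C)O[C@H]1C[C@@H](C)[C@@H](OC(C)=O)CC[C@@]2(C)O[C@H]2[C@H]2OC(=O)C(CO[Si](C)(C)C(C)(C)C)=C12
A4 | alternative 2 | open-chain β-iodo enoate (iodine cis to the methyl ester) tethered to the C6 epoxy aldehyde | COC(=O)/C(CO[Si](C)(C)C(C)(C)C)=C(\I)[C@@H](O[Si](C)(C)C(C)(C)C)C[C@@H](C)[C@@H](OC(C)=O)CC[C@@]1(C)O[C@H]1C=O
A5 | alternative 3 | ten-membered C7 ketone with C10 methyl, C1 methyl enol ether, Z C4=C5 alkene and C6 silyl ether | O=C1CC[C@@H](C)/C(OC)=C/C/C(C)=C\[C@H]1O[Si](C)(C)C(C)(C)C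
A6 | alternative 3 | 1-vinylcyclohex-3-en-1-ol with 2-silyloxy, 4-methyl and trans 6-[(Z)-1-methoxyprop-1-enyl] groups | C=C[C@@]1(O)[C@H](O[Si](C)(C)C(C)(C)C)C=C(C)C[C@@H]1/C(OC)=C/C
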